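All runs are simulated on assumed constants.

- Time is the plainest setting of a catalysed flask. While the catalyst turns over at a steady pace, target grows along a straight line, and the fraction of the charge converted is mean turnover rate × time × catalyst loading, the loading being catalyst charged over starting material charged.

| flask | starting material | coupling partner | scavenger | free catalyst | remark | time |
|---|---|---|---|---|---|---|
| north-west | 0.051 M | 0.39 M | 0.039 M | 1 mM | run made earlier |  |
| north-east | 0.43 M | 0.39 M | 0.039 M | 1 mM | run made earlier |  |
| west | 0.13 M | 0.39 M | 0.058 M | 1 mM | run made earlier |  |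
| alpha | 0.080 M | 0.390 M | 0.0390 M | 1.0 mM |  | 40 min |
| gamma | 0.50 M | 0.390 M | 0.0390 M | 1.0 mM |  | 40 min |
| beta | 0.13 M | 0.390 M | 0.120 M | 0.50 mM |  | 40 min |
| delta | 0.13 M | 0.390 M | 0.0390 M | 1.0 mM |  | 40 min |
| eta | 0.040 M | 0.600 M | 0.0390 M | 1.5 mM |  | 40 min |
| zeta | 0.20 M | 0.600 M | 0.0390 M | 3.0 mM |  | 40 min |

| run | time / min | target / % | starting material / % |
|---|---|---|---|
| north-west | 6.00 | 12.2 | 85.8 |
| north-west | 12.0 | 24.5 | 73.9 |
| north-west | 15.0 | 29.7 | 69.5 |
| north-west | 25.0 | 46.7 | 51.8 |
| north-west | 30.0 | 54.2 | 44.6 |
| north-east | 2.50 | 0 | 99.9 |
| north-east | 4.00 | 1.5 | 99.2 |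
| north-east | 8.00 | 1.4 | 98.2 |
| north-east | 15.0 | 2.1 | 96.5 |
| north-east | 30.0 | 4.5 | 94.9 |
| west | 6.00 | 6.5 | 95.2 |
| west | 12.0 | 9.8 | 89.8 |
| west | 15.0 | 11.7 | 87.0 |
| west | 25.0 | 19.3 | 76.8 |
| west | 30.0 | 24.0 | 72.6 |

(each reading ± 1 percentage point)

- the flasks put in order of amount of target, in percent of the starting material charged, best first, at 40 min (alpha / gamma / beta / delta / eta / zeta)
- the amount of target, in percent of the starting material charged of the flask you put first, at 40 min
- the amount of target, in percent of the starting material charged of the flask you put last, at 40 min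

- no earlier run changes the charge of free catalyst; that part of a forecast is a guess
- a reading of starting material is of its free form alone

- The north-west run, with 54.2 % of target at 30.0 min and a loading of 1.96 %, gives 0.921 min⁻¹: this is the mean turnover rate, target made per minute per catalyst charged, the usual turnover frequency.
- Replacing that run's curve by its mean costs little: the line gives 27.1 % at 15.0 min, and the reading is 29.7 %.
- Starting material: at the same catalyst charge, a heavier charge of starting material lowers the loading, so by hand the north-east run should reach 6.43 % at 30.0 min, but it reads 4.5 %. Its own mean rate is 0.645 min⁻¹, lower than the north-west value.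
- Catalyst: the loading enters as a plain factor, which no earlier run tests, so this is a guess. The west run's rate, 1.04 min⁻¹, gives delta 32.0 %, beta 16.0 % and zeta 62.4 %. Alpha gets 46.1 % to 52.0 %, and the north-east rate gives gamma 5.16 %.
- Coupling partner: the earlier runs share a charge of 0.39 M, so my reckoning keeps the rates unchanged for eta and zeta, again a guess.
- Scavenger: the west run holds 0.058 M against 0.039 M in the north-west run, and its starting material differs too, so these two runs do not separate the two effects.
- Eta: at the north-west rate the line reaches the whole charge in 28.9 min, sooner than 40 min. My reckoning therefore puts eta first, near completion, with the size of the shortfall open.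
- The forecast, holding that the “rate barely depends on conversion”, gives eta > zeta > alpha > delta > beta > gamma, with 96 % on top and 5 % at the bottom.
- The flasks give eta > zeta > alpha > delta > beta > gamma, with 91.9 % and 4.42 %. The forecast's order stands, and both of its numbers lie within their margins.

    catalyst intermediate B → released group + catalyst intermediate C (k = 0.142 s⁻¹)
    catalyst intermediate C → free catalyst + target (k = 0.0474 s⁻¹)
    scavenger + released group → scavenged by-product (k = 0.129 M⁻¹ s⁻¹)
    coupling partner + free catalyst ⇌ catalyst intermediate A (K = 7.30 M⁻¹, k = 32.5 M⁻¹ s⁻¹)
    starting material + released group ⇌ idle adduct, settled at all times (K = 3.27 M⁻¹)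
    starting material + catalyst intermediate A → catalyst intermediate B (k = 1.32 M⁻¹ s⁻¹)
    starting material + catalyst intermediate B ⇌ idle complex, settled at all times (K = 22.7 M⁻¹)

- In eta at 40.0 min, starting material has a half-life of 8.0 min by its step with catalyst intermediate A, far longer than the 0.24 min of catalyst intermediate C by its step to free catalyst and target, and catalyst intermediate A, the resting state at that moment, holds 73.3 % of the catalyst. Half of that step's turnover in eta up to 40 min is done by 13.1 min, earlier than the 20.0 min of a straight line, and eta's mean rate over 40 min comes to 0.612 min⁻¹, lower than the north-west value.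
- A neighbour of eta with 3.8 × 10⁻⁴ M of free catalyst has a loading of 0.950 %, so the north-west rate gives 35.0 % at 40 min, with the line's emptying time at 114 min. That neighbour gives 36.2 %.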